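# Proposed total synthesis of CNP0253700.4 by B-alkyl Suzuki–Miyaura closure of ring C on a dihydrocoumarin enol phosphate

## Analysis of the target

The target (28) is tetracyclic. Ring A is a fully substituted phloroglucinol ring with two formyl groups and two free phenols. It is joined through an aryl ether to a dihydropyran (ring B). Ring B shares its C4–C5 bond with a nine-membered carbocycle (ring C), which carries an exocyclic methylene at C8 and is trans-fused at C1–C9 to a gem-dimethylcyclobutane (ring D). Numbering used throughout: ring C runs C1–C2–C3–C4–C5–C6–C7–C8–C9, ring D is C1–C9–C10–C11, and C1′ is the CHPh carbon between C5 and ring A.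

There are five stereocentres. C1 (R) and C9 (S) are trans on the cyclobutane. C4 (R, quaternary: aryl-O, CH3, C3, C5), C5 (S) and C1′ (R) are contiguous. The C4 methyl and H5 are anti, so rings B and C are trans-fused. H5 and H1′ are anti, so C6 is trans to phenyl, and methyl and phenyl lie on opposite faces of ring B. The triad and the cyclobutane pair are separated by two methylene bridges on either side, so neither can be relied on to control the other.

The sensitive parts are the C8 methylene beside the strained cyclobutane (protonation gives a cyclobutylcarbinyl cation, and any cation at C4 can be trapped across the ring), the tertiary alkyl aryl ether at C4, the two salicylaldehyde-type formyl groups and the free phenols. The hard problems are the nine-membered ring, the quaternary C4 inside it, and the absolute relationship between the triad and the cyclobutane.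

The strategy rests on C4. It carries the ring-B aryl ether oxygen, a methyl group and two carbon chains, so it is a ketal-level carbon with one oxygen replaced by methyl. It can therefore be traced to the carbonyl carbon of a 4-phenyl-3,4-dihydrocoumarin, in which ring A, the ring-B oxygen, C4, C5 and C1′ are already assembled. That carbonyl takes C3 through its enol phosphate and then the methyl group through its oxocarbenium ion.

## Retrosynthetic reasoning

**Formyl groups (28 ⇒ 26).** The two aryl–CHO bonds are cut first. The aldehydes and their hydrogen-bonded phenols would not survive an ylide, an organoaluminium reagent, a borane or strong base. The two open positions of ring A in 26 are the only nucleophilic aryl carbons, so a Vilsmeier–Haack reaction can only go there. It must formylate twice without protonating the C8 methylene.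

**C8 methylene and phenol protection (26 ⇒ 25 ⇒ 24 ⇒ 23).** The C8=CH2 bond is cut to the ketone 25 (Wittig reaction). The benzyl ethers are removed by hydrogenolysis at the ketone stage (25 from 24), before any alkene exists and without acid. The ketone is kept as a dioxolane (23) during all chemistry that makes C4 cationic, because a C4 cation and a C8 alkene are 1,5-related across ring C and would cyclise.

**C4 methyl (23 ⇒ 22 ⇒ 21).** The C4–CH3 bond is cut heterolytically to the ring-B oxocarbenium ion and an organoaluminium methyl donor. The methoxy ketal 22 is its stable precursor. 22 comes from the enol ether 21 by adding a proton to C5 and an alcohol to C4 under acid. This makes the quaternary centre from a planar carbon and lets C5 and C4 be set relative to C1′.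

**Ring C (21 ⇒ 19, through 20).** The C3–C4 bond is cut. It is the only ring-C bond that joins a carbon of acyl oxidation level to a plain methylene. One end is available as a lactone-derived ketene acetal phosphate and the other as a terminal vinyl group that a dialkylborane turns into a primary alkylborane. No extra functional group has to be installed in ring C and removed again. The forward reaction must close a nine-membered ring by sp3–sp2 coupling under zerovalent palladium and leave the enol ether needed for the next disconnection.

**C5–C6 (19 ⇒ 18 ⇒ 4 + 17).** The phosphate 19 comes from lactone 18 by O-phosphorylation of its enolate. 18 comes from lactone 4 and the primary iodide 17 by enolate alkylation. The configuration created at C5 is erased in 19, so this bond can be made without stereochemical demands.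

**C1′–phenyl (4 ⇒ 2 + 3; 2 ⇒ 1).** Conjugate addition of 3 to the protected coumarin 2 under a chiral rhodium bisphosphine catalyst sets C1′ in absolute terms at the outset. Every later centre of the triad is relayed from it. 2 is the bis-benzyl ether of commercial 1.

**Side arm of the cyclobutane (17 ⇒ 15 ⇒ 13 + 14 ⇒ 12).** C6 and C7 come from 14 by acyl substitution on the Weinreb amide 13 (C7–C8 bond). The enone 15 is converted in one operation into the β-iodo ketal 17: iodide adds to C6 and the dioxolane forms at C8.

**Cyclobutane (12 ⇒ 9 ⇒ 7).** The four-membered ring is traced to a cyclopentanone by a retro-Wolff step: the carboxyl carbon C8 of 12 is the former ring carbonyl of the diazo ketone 9. Direct [2+2] routes to a 1,2-trans-3,3-dimethylcyclobutane with two different substituents raise regio- and enantiocontrol problems. The five-membered precursor lets C1 be set by conjugate addition and lets C9 settle thermodynamically in the epimerisable ester.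

**C1–C2 (7 ⇒ 5 + 6).** Asymmetric conjugate addition of the vinyl group of 6 to enone 5 sets C1 and supplies C2 and C3.

## Alternatives that were turned down

**Alternative 1: enzymatic construction of ring A.**
- **Disconnection and key step:** ring A is removed. A type 3 polyketide synthase would load the enoyl thioester A2 (C1′ as the thioester carbonyl on a C4=C5 alkene of the complete ring C–D system), extend it with three malonyl units and close by Claisen cyclisation to the acylphloroglucinol A1.
- **For:** four C–C bonds form in water without protecting groups, and the acyl group is placed regiospecifically.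
- **Against:** A2 already contains the nine-membered ring and the trans-cyclobutane, so the real difficulty is moved into the starter unit. An α,β-disubstituted enoyl starter on a medium ring lies far outside the small aliphatic or cinnamoyl starters these enzymes accept. After A1, C1′ is a ketone, so the phenyl group, ring B with its quaternary C4, and C5 all remain to be set without a controlling element, beside the exocyclic alkene.
- **Comparison:** on protecting-group economy for ring A this route is stronger. The chosen route buys ring A in 1 and instead offers catalyst control at C1′ and a convergent union.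

**Alternative 2: macrocyclising Kabbe condensation.**
- **Disconnection and key step:** C4–C5 and O–C4 are cut together. The seco compound A4 (a 2-hydroxyaryl ketone whose α-methylene is C5, tethered to the C4 methyl ketone) would condense under secondary amine catalysis at high dilution, and the phenol would then add to C4, giving chromanone A3.
- **For:** one operation closes rings B and C and makes C4 with its oxygen and methyl group. Because the oxa-Michael step is reversible and C5 is α to the C1′ carbonyl, the ring fusion can settle thermodynamically. On that point it is at least as good as the oxocarbenium methylation used here.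
- **Against:** the C–C step is an aldol-type condensation that must form a nine-membered ring with a tetrasubstituted alkene, in competition with enamine formation at the wrong ketone and with oligomerisation. A3 still lacks phenyl. It would have to be added to a hindered diortho-substituted aryl ketone and the benzylic alcohol reduced under ionising conditions, with the C8 methylene already present. C1′ would thus be set last, by substrate control only.
- **Comparison:** the chosen route reverses the order. C1′ is set first by catalysis, and the ring closure is an irreversible cross-coupling that generates no competing nucleophile.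

**Alternative 3: aryne annulation on a terpene-derived hydroxy enoate.**
- **Disconnection and key step:** the aryl–O and aryl–C1′ bonds are cut. The tertiary alkoxide of hydroxy enoate A6 (to be made from the commercial sesquiterpene A8) would add to the aryne released by fluoride from silyl triflate A7, and the aryl anion would attack the C5 ester, giving alkylidene chromanone A5.
- **For:** A8 supplies rings C and D, C1, C9 and the C4 methyl group. In step count for the carbon skeleton this is clearly stronger than the route chosen here.
- **Against:** a hindered tertiary alkoxide is a poor aryne nucleophile, and the aryne can undergo ene reactions with the two alkenes. Making A6 requires a carboxyl group at C5 next to a C4 carbinol on the terpene skeleton, which is not a short or regiochemically safe operation. After A5, C5 (enone reduction) and C1′ (phenyl addition, then benzylic deoxygenation) must both be set late by substrate control, under conditions that threaten the C8 alkene and the C4 ether.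
- **Comparison:** the chosen route is longer, but it does not depend on the terpene pool, carries the phenyl-bearing centre from the second step, and does all cationic chemistry while C8 is masked.

Key step: step 11

Assumption: (R)-SEGPHOS on 2 and (S)-BINAP on 5 are taken to give the same facial sense as on unsubstituted coumarin and cyclopent-2-enone; if the substituents reverse it, the mirror-image ligand is used.
Assumption: 1, 3, 5, 6 and 14 are catalogue compounds.

## Route

Step 1
Reactants: 1 5,7-dihydroxy-2H-chromen-2-one
Product: 2 5,7-bis(benzyloxy)-2H-chromen-2-one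
Conditions: BnBr (2.4 equiv), K2CO3, DMF, 60 °C
Reagents that add atoms: benzyl bromide, BrCc1ccccc1
Why: Williamson etherification of both phenols. Benzyl ethers tolerate the amide bases, the borane, AlMe3 and aqueous acid used later and are removed by hydrogenolysis before the acid-sensitive alkene exists.

Step 2
Reactants: 2 5,7-bis(benzyloxy)-2H-chromen-2-one; 3 phenylboronic acid
Product: 4 (4R)-5,7-bis(benzyloxy)-4-phenylchroman-2-one
Conditions: Rh(acac)(C2H4)2 (3 mol %), (R)-SEGPHOS (3.3 mol %), 3 (excess), dioxane/H2O 10:1, 60 °C
Reagents that add atoms: none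
Why: Hayashi–Miyaura asymmetric 1,4-addition: the phenylrhodium species inserts the coumarin C3=C4 bond on one enantioface and water protonates the rhodium enolate. C1′ (R) is set by the ligand and is not touched again.

Step 3
Reactants: 5 4,4-dimethylcyclopent-2-en-1-one; 6 potassium trifluoro(vinyl)borate
Product: 7 (3S)-3-ethenyl-4,4-dimethylcyclopentan-1-one
Conditions: [Rh(cod)2]PF6 (3 mol %), (S)-BINAP (3.3 mol %), toluene/H2O 4:1, 100 °C
Reagents that add atoms: none
Why: Rhodium-catalysed asymmetric conjugate addition of an alkenyltrifluoroborate (Hayashi–Miyaura type). The ligand selects the enone face and sets the future C1 next to the gem-dimethyl carbon; this centre is not epimerisable afterwards.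

Step 4
Reactants: 7 (3S)-3-ethenyl-4,4-dimethylcyclopentan-1-one
Product: 9 (3S)-2-diazo-3-ethenyl-4,4-dimethylcyclopentan-1-one, via trifluoroacetyl ketone 8 (not isolated)
Conditions: LiN(SiMe3)2, THF, −78 °C; CF3CO2CH2CF3; then MsN3, Et3N, H2O (1 equiv), MeCN, rt
Reagents that add atoms: methanesulfonyl azide, CS(=O)(=O)N=[N+]=[N-]; 2,2,2-trifluoroethyl trifluoroacetate, O=C(OCC(F)(F)F)C(F)(F)F (its atoms stay in 8 only)
Why: Detrifluoroacetylative (Regitz-type) diazo transfer. Kinetic deprotonation should occur at C2, the methylene flanked by the CH(vinyl) carbon, not at C5, which is neopentyl-like beside the quaternary carbon, so the diazo group is placed where ring contraction gives the 1,2-disubstituted cyclobutane.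

Step 5
Reactants: 9 (3S)-2-diazo-3-ethenyl-4,4-dimethylcyclopentan-1-one
Product: 12 methyl (1S,2R)-2-ethenyl-3,3-dimethylcyclobutane-1-carboxylate, via ketene 10 (not isolated), via cis ester 11 (not isolated)
Conditions: hν (300 nm, Pyrex), MeOH, rt; then NaOMe (0.3 equiv), MeOH, rt
Reagents that add atoms: methanol, CO
Why: Photochemical Wolff rearrangement: the cyclic diazo ketone is locked s-cis, C5 migrates with loss of N2, and methanol traps the ketene. The vinyl-bearing centre does not take part and is retained; methoxide then epimerises the ester-bearing carbon (C9) to the more stable trans arrangement.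

Step 6
Reactants: 12 methyl (1S,2R)-2-ethenyl-3,3-dimethylcyclobutane-1-carboxylate
Product: 13 (1S,2R)-2-ethenyl-N-methoxy-N,3,3-trimethylcyclobutane-1-carboxamide
Conditions: MeNH(OMe)·HCl, iPrMgCl, THF, −20 → 0 °C
Reagents that add atoms: N,O-dimethylhydroxylamine hydrochloride, CNOC.Cl
Why: Aminolysis of the ester by the chloromagnesium amide made in the flask (Weinreb amide formation). Any epimerisation at C9 returns to the trans isomer.

Step 7
Reactants: 13 (1S,2R)-2-ethenyl-N-methoxy-N,3,3-trimethylcyclobutane-1-carboxamide; 14 vinylmagnesium bromide
Product: 15 1-[(1S,2R)-2-ethenyl-3,3-dimethylcyclobutyl]prop-2-en-1-one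
Conditions: CH2=CHMgBr, THF, −20 → 0 °C; inverse quench into cold 1 M HCl
Reagents that add atoms: none
Why: Weinreb ketone synthesis: the chelated tetrahedral adduct prevents over-addition and brings in C6 and C7. The cold acidic quench keeps the liberated amine from adding to the enone.

Step 8
Reactants: 15 1-[(1S,2R)-2-ethenyl-3,3-dimethylcyclobutyl]prop-2-en-1-one
Product: 17 2-[(1S,2R)-2-ethenyl-3,3-dimethylcyclobutyl]-2-(2-iodoethyl)-1,3-dioxolane, via iodo silyl enol ether 16 (not isolated)
Conditions: Me3SiI, CH2Cl2, −78 °C; then HOCH2CH2OH, −78 °C → rt
Reagents that add atoms: iodotrimethylsilane, C[Si](C)(C)I; ethane-1,2-diol, OCCO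
Why: Silyl iodide adds in conjugate fashion to the enone to give the γ-iodo silyl enol ether, which the diol converts into the dioxolane under the acid released (one-pot β-iodo ketal formation from a vinyl ketone). The isolated vinyl group does not react at low temperature, and C9 stays trans.

Step 9
Reactants: 4 (4R)-5,7-bis(benzyloxy)-4-phenylchroman-2-one; 17 2-[(1S,2R)-2-ethenyl-3,3-dimethylcyclobutyl]-2-(2-iodoethyl)-1,3-dioxolane
Product: 18 (3S,4R)-5,7-bis(benzyloxy)-3-{2-[2-((1S,2R)-2-ethenyl-3,3-dimethylcyclobutyl)-1,3-dioxolan-2-yl]ethyl}-4-phenylchroman-2-one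
Conditions: LiN(SiMe3)2, THF, −78 °C; then 17, DMPU, −78 → −30 °C
Reagents that add atoms: none
Why: Lactone enolate alkylation (SN2 on a primary iodide, accelerated by DMPU). The electrophile should enter anti to the C1′ phenyl group and give the trans lactone; the new centre (C5) is flattened again in step 10, so its ratio is not critical.

Step 10
Reactants: 18 (3S,4R)-5,7-bis(benzyloxy)-3-{2-[2-((1S,2R)-2-ethenyl-3,3-dimethylcyclobutyl)-1,3-dioxolan-2-yl]ethyl}-4-phenylchroman-2-one
Product: 19 (4R)-5,7-bis(benzyloxy)-3-{2-[2-((1S,2R)-2-ethenyl-3,3-dimethylcyclobutyl)-1,3-dioxolan-2-yl]ethyl}-4-phenyl-4H-chromen-2-yl diphenyl phosphate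
Conditions: KN(SiMe3)2, THF/HMPA, −78 °C; then (PhO)2P(O)Cl
Reagents that add atoms: diphenyl chlorophosphate, O=P(Cl)(Oc1ccccc1)Oc1ccccc1
Why: The remaining α-proton (H5) is removed and the potassium enolate is phosphorylated on oxygen by the hard chlorophosphate (formation of a lactone-derived ketene acetal phosphate). C1′ is benzylic but not α to the carbonyl and is not deprotonated.

Step 11
Reactants: 19 (4R)-5,7-bis(benzyloxy)-3-{2-[2-((1S,2R)-2-ethenyl-3,3-dimethylcyclobutyl)-1,3-dioxolan-2-yl]ethyl}-4-phenyl-4H-chromen-2-yl diphenyl phosphate
Product: 21 ring-C-closed 4H-chromene enol ether (C4=C5; C8 dioxolane; 5,7-bis(benzyloxy); 1R,9S,1′S), via alkylborane 20 (not isolated)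
Conditions: 9-BBN dimer, THF, 0 °C → rt; then 3 M aq. Cs2CO3, slow addition to Pd(dppf)Cl2·CH2Cl2 (15 mol %), AsPh3 (30 mol %), DMF/THF/H2O, 50 °C, 1 mM
Reagents that add atoms: none
Why: Proposed new method: 9-BBN adds to the monosubstituted vinyl group with boron on the terminal carbon C3 and leaves the tetrasubstituted, electron-rich ketene acetal alone; zerovalent palladium (formed from the divalent palladium precatalyst) then inserts into the C4–O(phosphate) bond, the base-activated borate 20 transfers its primary alkyl group to palladium, and reductive elimination forms C3–C4. The closest known reactions are the intermolecular B-alkyl Suzuki–Miyaura coupling of lactone-derived ketene acetal phosphates and B-alkyl Suzuki–Miyaura macrocyclisations onto alkenyl halides, which have given nine-membered carbocycles; new here is ring closure onto a phosphate that is fully substituted at C5 and derived from an aryl lactone. Ring C closes as a nine-membered carbocycle by sp3–sp2 coupling through a ten-membered alkyl(alkenyl)palladacycle of divalent palladium. The flat C4=C5 unit, which is cis within ring C as in the isocaryophyllene series, and the trans cyclobutane bonds remove much of the tether's freedom. No stereocentre is formed and C1, C9 and C1′ cannot epimerise under these conditions (the C1′ descriptor changes to S only because the priorities change). The step needs chemoselective hydroboration, which the difference between a vinyl group and a tetrasubstituted enol ether secures; cyclisation over oligomerisation, which slow addition at about 1 mM secures; and reductive elimination faster than β-hydride elimination, for which the wide bite angle of dppf is chosen. Phosphate lost to hydrolysis returns lactone 18, which can be recycled.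

Step 12
Reactants: 21 ring-C-closed 4H-chromene enol ether (C4=C5; C8 dioxolane; 5,7-bis(benzyloxy); 1R,9S,1′S)
Product: 22 C4 methoxy ketal (1R,4R,5S,9S,1′R; OMe axial at C4; C6 trans to phenyl; C8 dioxolane; 5,7-bis(benzyloxy))
Conditions: CSA (10 mol %), MeOH (20 equiv), CH2Cl2, 40 °C; Et3N quench
Reagents that add atoms: methanol, CO
Why: Acid-catalysed addition of an alcohol to an enol ether: protonation at C5 gives the ring-B oxocarbenium ion, which methanol captures. At 40 °C the ketal re-ionises and loses H5 reversibly, so the C5 epimers equilibrate through 21; the epimer with C6 trans to phenyl is expected to prevail because it alone can place phenyl, C6 and C3 equatorially on the ring-B half-chair with the methoxy group axial. Both C4 anomers are usable, since C4 is ionised again in step 13, and the limited amount of methanol leaves the hindered dioxolane in place.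

Step 13
Reactants: 22 C4 methoxy ketal (1R,4R,5S,9S,1′R; OMe axial at C4; C6 trans to phenyl; C8 dioxolane; 5,7-bis(benzyloxy))
Product: 23 (1R,4R,5S,9S,1′R)-C4-methyl chroman (C8 dioxolane; 5,7-bis(benzyloxy))
Conditions: AlMe3 (4 equiv), CH2Cl2, −78 → −20 °C; aq. potassium sodium tartrate
Reagents that add atoms: trimethylaluminium, C[Al](C)C
Why: Lewis-acid substitution of a ketal by an organoaluminium reagent through an oxocarbenium ion: AlMe3 binds the more basic methoxy oxygen, methoxide leaves, and the aluminate returns a methyl group to C4. Attack is axial on the half-chair with C6 equatorial and comes from the face opposite the C1′ phenyl group, which gives 4R with methyl cis to C6 and ring C fused through two equatorial bonds. The cyclic, hindered dioxolane re-closes after any ionisation and should survive at this temperature.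

Step 14
Reactants: 23 (1R,4R,5S,9S,1′R)-C4-methyl chroman (C8 dioxolane; 5,7-bis(benzyloxy))
Product: 24 (1R,4R,5S,9S,1′R)-C8 ketone (5,7-bis(benzyloxy))
Conditions: 1 M aq. HCl/THF 1:4, 40 °C
Reagents that add atoms: water, O
Why: Acid hydrolysis of the dioxolane. No alkene is present, the 2,2-dialkylchroman ether tolerates dilute aqueous acid, and C9 (α to the ketone) stays trans because the trans-fused four–nine system is the more stable one.

Step 15
Reactants: 24 (1R,4R,5S,9S,1′R)-C8 ketone (5,7-bis(benzyloxy))
Product: 25 (1R,4R,5S,9S,1′R)-C8 ketone with free 5,7-phenols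
Conditions: H2 (1 atm), 10% Pd on carbon, EtOAc/MeOH, rt
Reagents that add atoms: none
Why: Hydrogenolysis of the two benzyl ethers, done before the alkene is made. The ketone, the diarylmethine C1′–H and the non-benzylic C4–O bond are not reduced under these conditions.

Step 16
Reactants: 25 (1R,4R,5S,9S,1′R)-C8 ketone with free 5,7-phenols
Product: 26 (1R,4R,5S,9S,1′R)-8-methylene diphenol (the target without its formyl groups)
Conditions: Ph3PCH3Br (6 equiv), KOtBu (5.8 equiv), THF, rt → 60 °C
Reagents that add atoms: methylenetriphenylphosphorane, C=P(c1ccccc1)(c1ccccc1)c1ccccc1 (from methyltriphenylphosphonium bromide, C[P+](c1ccccc1)(c1ccccc1)c1ccccc1.[Br-])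
Why: Wittig methylenation of the hindered C8 ketone. Two equivalents of ylide are spent as base on the phenols, whose phenoxides are inert, and the excess olefinates the ketone; the basic medium cannot harm the C9 configuration because trans is the stable fusion.

Step 17
Reactants: 26 (1R,4R,5S,9S,1′R)-8-methylene diphenol (the target without its formyl groups)
Product: 28 CNP0253700.4 (1R,4R,5S,9S,1′R), via bis-iminium salt 27 (not isolated)
Conditions: POCl3 (4 equiv), DMF, 0 °C → rt; then aq. NaOAc, rt
Reagents that add atoms: N,N-dimethylformamide, CN(C)C=O; water, O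
Why: Twofold Vilsmeier–Haack formylation: the chloroiminium ion attacks the two open ring-A positions, each ortho or para to three oxygen donors, and buffered hydrolysis releases the aldehydes. DMF buffers the acid formed, and the arene is far more nucleophilic than the 1,1-disubstituted alkene, so C8=CH2 should be spared at 0 °C to rt.

## Compound list

1 | 5,7-dihydroxy-2H-chromen-2-one | O=c1ccc2c(O)cc(O)cc2o1 | starting material
2 | 5,7-bis(benzyloxy)-2H-chromen-2-one | O=c1ccc2c(OCc3ccccc3)cc(OCc3ccccc3)cc2o1 | intermediate
3 | phenylboronic acid | OB(O)c1ccccc1 | starting material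
4 | (4R)-5,7-bis(benzyloxy)-4-phenylchroman-2-one | O=C1C[C@H](c2ccccc2)c2c(OCc3ccccc3)cc(OCc3ccccc3)cc2O1 | intermediate
5 | 4,4-dimethylcyclopent-2-en-1-one | O=C1C=CC(C)(C)C1 | starting material
6 | potassium trifluoro(vinyl)borate | C=C[B-](F)(F)F.[K+] | starting material
7 | (3S)-3-ethenyl-4,4-dimethylcyclopentan-1-one | C=C[C@@H]1CC(=O)CC1(C)C | intermediate
8 | 3-ethenyl-4,4-dimethyl-2-(trifluoroacetyl)cyclopentan-1-one (C3 as in 7; C2 epimers and enol form) | C=C[C@@H]1C(C(=O)C(F)(F)F)C(=O)CC1(C)C | intermediate (not isolated)
9 | (3S)-2-diazo-3-ethenyl-4,4-dimethylcyclopentan-1-one | C=C[C@@H]1C(=[N+]=[N-])C(=O)CC1(C)C | intermediate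
10 | (2S)-(2-ethenyl-3,3-dimethylcyclobutylidene)methanone (ketene) | C=C[C@H]1C(C)(C)CC1=C=O | intermediate (not isolated)
11 | methyl (1R,2R)-2-ethenyl-3,3-dimethylcyclobutane-1-carboxylate (cis) | C=C[C@H]1C(C)(C)C[C@H]1C(=O)OC | intermediate (not isolated)
12 | methyl (1S,2R)-2-ethenyl-3,3-dimethylcyclobutane-1-carboxylate (trans) | C=C[C@H]1C(C)(C)C[C@@H]1C(=O)OC | intermediate
13 | (1S,2R)-2-ethenyl-N-methoxy-N,3,3-trimethylcyclobutane-1-carboxamide | C=C[C@H]1C(C)(C)C[C@@H]1C(=O)N(C)OC | intermediate
14 | vinylmagnesium bromide | C=C[Mg]Br | starting material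
15 | 1-[(1S,2R)-2-ethenyl-3,3-dimethylcyclobutyl]prop-2-en-1-one | C=C[C@H]1C(C)(C)C[C@@H]1C(=O)C=C | intermediate
16 | {[1-((1S,2R)-2-ethenyl-3,3-dimethylcyclobutyl)-3-iodoprop-1-en-1-yl]oxy}trimethylsilane | C=C[C@H]1C(C)(C)C[C@@H]1C(O[Si](C)(C)C)=CCI | intermediate (not isolated)
17 | 2-[(1S,2R)-2-ethenyl-3,3-dimethylcyclobutyl]-2-(2-iodoethyl)-1,3-dioxolane | C=C[C@H]1C(C)(C)C[C@@H]1C1(CCI)OCCO1 | intermediate
18 | (3S,4R)-5,7-bis(benzyloxy)-3-{2-[2-((1S,2R)-2-ethenyl-3,3-dimethylcyclobutyl)-1,3-dioxolan-2-yl]ethyl}-4-phenylchroman-2-one | C=C[C@H]1C(C)(C)C[C@@H]1C1(OCCO1)CC[C@@H]1C(=O)Oc2cc(OCc3ccccc3)cc(OCc3ccccc3)c2[C@H]1c1ccccc1 | intermediate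
19 | (4R)-5,7-bis(benzyloxy)-3-{2-[2-((1S,2R)-2-ethenyl-3,3-dimethylcyclobutyl)-1,3-dioxolan-2-yl]ethyl}-4-phenyl-4H-chromen-2-yl diphenyl phosphate | C=C[C@H]1C(C)(C)C[C@@H]1C1(OCCO1)CCC1=C(OP(=O)(Oc2ccccc2)Oc2ccccc2)Oc2cc(OCc3ccccc3)cc(OCc3ccccc3)c2[C@H]1c1ccccc1 | intermediate (key-step precursor)
20 | 19 with the ethenyl group converted into a 2-(9-borabicyclo[3.3.1]nonan-9-yl)ethyl group | B1(CC[C@H]2C(C)(C)C[C@@H]2C2(OCCO2)CCC2=C(OP(=O)(Oc3ccccc3)Oc3ccccc3)Oc3cc(OCc4ccccc4)cc(OCc4ccccc4)c3[C@H]2c2ccccc2)C2CCCC1CCC2 | intermediate (not isolated)
21 | ring-C-closed 4H-chromene enol ether: C3–C4 bond formed, C4=C5, C8 as 1,3-dioxolane, 5,7-bis(benzyloxy) on ring A, (1R,9S,1′S) | C12(OCCO1)CCC3=C(CC[C@@H]4[C@@H]2CC4(C)C)Oc1cc(OCc5ccccc5)cc(OCc5ccccc5)c1[C@H]3c1ccccc1 | intermediate (key-step product)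
22 | C4 methoxy ketal of 21: (1R,4R,5S,9S,1′R), OMe axial at C4, H5 anti to H1′, C8 dioxolane, 5,7-bis(benzyloxy); the minor C4 anomer is carried along | C12(OCCO1)CC[C@H]3[C@H](c4ccccc4)c4c(OCc5ccccc5)cc(OCc5ccccc5)cc4O[C@]3(OC)CC[C@@H]3[C@@H]2CC3(C)C | intermediate
23 | (1R,4R,5S,9S,1′R)-C4-methyl chroman, C8 dioxolane, 5,7-bis(benzyloxy) | C12(OCCO1)CC[C@H]3[C@H](c4ccccc4)c4c(OCc5ccccc5)cc(OCc5ccccc5)cc4O[C@]3(C)CC[C@@H]3[C@@H]2CC3(C)C | intermediate
24 | (1R,4R,5S,9S,1′R)-C8 ketone, 5,7-bis(benzyloxy) | O=C1CC[C@H]2[C@H](c3ccccc3)c3c(OCc4ccccc4)cc(OCc4ccccc4)cc3O[C@]2(C)CC[C@@H]2[C@@H]1CC2(C)C | intermediate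
25 | (1R,4R,5S,9S,1′R)-C8 ketone with free 5,7-phenols | O=C1CC[C@H]2[C@H](c3ccccc3)c3c(O)cc(O)cc3O[C@]2(C)CC[C@@H]2[C@@H]1CC2(C)C | intermediate
26 | (1R,4R,5S,9S,1′R)-8-methylene diphenol (target without formyl groups) | C=C1CC[C@H]2[C@H](c3ccccc3)c3c(O)cc(O)cc3O[C@]2(C)CC[C@@H]2[C@@H]1CC2(C)C | intermediate
27 | bis(N,N-dimethyliminium) dichloride of 28 (both ring-A CH=NMe2+ groups) | C=C1CC[C@H]2[C@H](c3ccccc3)c3c(O)c(C=[N+](C)C)c(O)c(C=[N+](C)C)c3O[C@]2(C)CC[C@@H]2[C@@H]1CC2(C)C.[Cl-].[Cl-] | intermediate (not isolated)
28 | CNP0253700.4, (1R,4R,5S,9S,1′R) | C=C1CC[C@H]2[C@H](c3ccccc3)c3c(O)c(C=O)c(O)c(C=O)c3O[C@]2(C)CC[C@@H]2[C@@H]1CC2(C)C | target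

## Step count and least certain steps

Total step count: 17. Longest linear sequence: 15 steps (5 → 28, steps 3 to 17). The arene branch (steps 1 and 2) joins at step 9.

**Step 11 (key step, Proposed new method).**
- What may go wrong: oligomerisation can outrun closure of the strained nine-membered ring. Oxidative addition at the fully substituted ketene acetal phosphate may be slow, so that hydrolysis of the phosphate by the aqueous base, protodeboronation or β-hydride elimination win. The step also presupposes that the phosphate made in step 10 survives handling.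
- Fallback with known reaction types, from 19 back to 21:
  - Stille coupling of 19 with Bu3SnCH=CH2 (Pd(PPh3)4, LiCl, THF, reflux), a coupling established for lactone-derived ketene acetal phosphates, would give the 2-vinyl-4H-chromene triene F1.
  - Ring-closing metathesis between the cyclobutyl vinyl group and the diene terminus (second-generation Hoveyda–Grubbs catalyst, toluene, 80 °C, 1 mM) would give the nine-membered cyclic diene F2 with a cis C2=C3 bond.
  - Diimide (2-nitrobenzenesulfonyl hydrazide, Et3N, CH2Cl2) would reduce only the disubstituted C2=C3 bond and return 21.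

**Step 12.**
- What may go wrong: the equilibrium at C5 may have too little bias, or equilibration may be incomplete. Kinetic protonation anti to phenyl probably favours the unwanted epimer. Prolonged acid may also exchange the dioxolane.
- Fallback, from 18 back to 22, keeping the C5 configuration fixed kinetically in step 9 by never planarising C5:
  - Hydroboration and oxidation of 18 (9-BBN; NaBO3·4H2O, mild acid work-up to re-close the lactone) would give the primary alcohol F3.
  - I2, PPh3 and imidazole would give the iodide F4.
  - SmI2 with HMPA in THF at high dilution would add the alkyl group to the lactone carbonyl in an intramolecular Barbier reaction and give the hemiketal F5, with C3–C4 formed and C5 untouched.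
  - PPTS in MeOH at 0 °C, too mild for ketal-to-enol-ether elimination, would give 22.
  - This detour also bypasses phosphate 19.

**Step 13.**
- What may go wrong: facial selectivity may be poor. Ionisation may occur on the wrong side (loss of the aryloxide, not the methoxide, which leads to ring opening). AlMe3 may attack the dioxolane.
- Fallback, from 22 back to 23:
  - Mild aqueous acid (AcOH/H2O/THF) would hydrolyse the C4 ketal to the hemiketal F5.
  - MeLi with CeCl3 in excess would add to its open keto form and give the phenol tertiary carbinol F6.
  - Catalytic TsOH in CH2Cl2 over 4 Å sieves would close ring B by capture of the tertiary C4 cation by the phenol, a reversible chair-like closure that should favour the trans-fused 23. C8 is still a ketal, so no alkene can intercept the cation.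

**Step 9.**
- What may go wrong: substitution on the unactivated iodide may be sluggish while the aryl ester enolate fragments to a ketene phenoxide and self-condenses, or the iodide may undergo elimination.
- Fallback, from 4 and 15 back to 18, by conjugate addition in place of substitution:
  - The lithium enolate of 4 would add to the vinyl ketone 15 (THF, −78 °C) to give the keto lactone F7.
  - Ketalisation with Me3SiOCH2CH2OSiMe3 and catalytic Me3SiOTf (CH2Cl2, −78 °C) would give 18.

**Step 2.**
- What may go wrong: insertion may be slow at an electron-rich coumarin whose C4 is crowded by the peri benzyloxy group, so that protodeboronation of 3 consumes the reagent, or selectivity may erode.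
- Fallback, from 2 back to 4:
  - Oxidative Heck arylation of 2 with 3 (Pd(OAc)2, 1,10-phenanthroline, O2, DMF, 80 °C) would give the 4-phenylcoumarin F8.
  - Copper hydride conjugate reduction (Cu(OAc)2, the DTBM-SEGPHOS enantiomer that delivers the 4R centre, a hydrosilane, t-BuOH, toluene) would set C1′ with a small nucleophile and, with over-reduction accepted, give the lactol F9.
  - Ag2CO3 on Celite (toluene, reflux) would oxidise F9 back to 4.

## Further compounds

F1 | step 11 | 2-vinyl-4H-chromene triene (19 with the phosphate replaced by ethenyl; 1′S by priority) | C=C[C@H]1C(C)(C)C[C@@H]1C1(OCCO1)CCC1=C(C=C)Oc2cc(OCc3ccccc3)cc(OCc3ccccc3)c2[C@H]1c1ccccc1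
F2 | step 11 | nine-membered cyclic diene (cis C2=C3 and C4=C5; otherwise as 21) | C12(OCCO1)CCC3=C(/C=C\[C@@H]4[C@@H]2CC4(C)C)Oc1cc(OCc5ccccc5)cc(OCc5ccccc5)c1[C@H]3c1ccccc1
F3 | step 12 | primary alcohol (18 with the ethenyl group converted into 2-hydroxyethyl) | OCC[C@H]1C(C)(C)C[C@@H]1C1(OCCO1)CC[C@@H]1C(=O)Oc2cc(OCc3ccccc3)cc(OCc3ccccc3)c2[C@H]1c1ccccc1
F4 | step 12 | primary iodide (18 with the ethenyl group converted into 2-iodoethyl) | ICC[C@H]1C(C)(C)C[C@@H]1C1(OCCO1)CC[C@@H]1C(=O)Oc2cc(OCc3ccccc3)cc(OCc3ccccc3)c2[C@H]1c1ccccc1
F5 | step 12 | C4 hemiketal of the closed ring system (22 with OH in place of OMe; C4 anomers; in equilibrium with its open keto phenol; also met in the fallback to step 13) | C12(OCCO1)CC[C@H]3[C@H](c4ccccc4)c4c(OCc5ccccc5)cc(OCc5ccccc5)cc4OC3(O)CC[C@@H]3[C@@H]2CC3(C)C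
F6 | step 13 | ring-B-opened phenol with C4 tertiary carbinol (C4 epimers; C5 and C1′ as in 22) | C12(OCCO1)CC[C@@H]([C@H](c3ccccc3)c3c(OCc4ccccc4)cc(OCc4ccccc4)cc3O)C(C)(O)CC[C@@H]3[C@@H]2CC3(C)C
F7 | step 9 | keto lactone (18 with the free C8 ketone in place of the dioxolane) | C=C[C@H]1C(C)(C)C[C@@H]1C(=O)CC[C@@H]1C(=O)Oc2cc(OCc3ccccc3)cc(OCc3ccccc3)c2[C@H]1c1ccccc1
F8 | step 2 | 5,7-bis(benzyloxy)-4-phenyl-2H-chromen-2-one | O=c1cc(-c2ccccc2)c2c(OCc3ccccc3)cc(OCc3ccccc3)cc2o1
F9 | step 2 | (4R)-5,7-bis(benzyloxy)-4-phenylchroman-2-ol (lactol, anomers) | OC1C[C@H](c2ccccc2)c2c(OCc3ccccc3)cc(OCc3ccccc3)cc2O1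
A1 | alternative 1 | 2,4,6-trihydroxyphenyl enone (acylphloroglucinol on C5 of the ring C–D system) | C=C1CC/C(C(=O)c3c(O)cc(O)cc3O)=C(C)\CC[C@@H]2[C@@H]1CC2(C)C
A2 | alternative 1 | starter enoyl thioester (N-acetylcysteamine thioester of the C5 carboxylic acid) | C=C1CC/C(C(=O)SCCNC(C)=O)=C(C)\CC[C@@H]2[C@@H]1CC2(C)C
A3 | alternative 2 | trans-fused chromanone, bis(methoxymethyl) ether | C=C1CC[C@H]2C(=O)c3c(OCOC)cc(OCOC)cc3O[C@]2(C)CC[C@@H]2[C@@H]1CC2(C)C
A4 | alternative 2 | seco keto phenol (2-hydroxyaryl ketone tethered to the C4 methyl ketone) | CC(=O)CC[C@@H]1[C@@H](C(=C)CCCC(=O)c2c(O)cc(OCOC)cc2OCOC)CC1(C)C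
A5 | alternative 3 | alkylidene chromanone (C1′ ketone, C5=C6) | C=C1C/C=C2/C(=O)c3c(OCOC)cc(OCOC)cc3O[C@]2(C)CC[C@@H]2[C@@H]1CC2(C)C
A6 | alternative 3 | hydroxy enoate (C4 tertiary alcohol, C5 methyl ester, C5=C6) | C=C1C/C=C(/C(=O)OC)[C@](C)(O)CC[C@@H]2[C@@H]1CC2(C)C
A7 | alternative 3 | 3,5-bis(methoxymethoxy)-2-(trimethylsilyl)phenyl trifluoromethanesulfonate | C[Si](C)(C)c1c(OCOC)cc(OCOC)cc1OS(=O)(=O)C(F)(F)F
A8 | alternative 3 | (−)-β-caryophyllene | C=C1CC/C=C(\C)CC[C@@H]2[C@@H]1CC2(C)C
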